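**Strategy.** Ring B is disconnected at the bond between the carbonyl carbon C1 and the side-chain-bearing carbon C2. The precursor is a 2-[(Z)-alkenyl]-2-hydroxybenzocyclobutenone, assembled from twofold-symmetric 3,6-dimethoxybenzocyclobutenedione and the dilithio derivative of (R)-6-methylhept-5-en-1-yn-3-ol, then semihydrogenated. On heating, 4π ring opening gives an o-quinoid dienylketene whose ketene carbon (C1) closes onto the alkene terminus (C2) by 6π electrocyclization; enolization and Ag2O oxidation deliver the quinone. The step exploits the para C1/C4 dioxygenation of ring B with hydrogen at C3 and the symmetry of ring A. C1' is set earlier by asymmetric transfer hydrogenation; esterification and oxidative demethylation complete the synthesis.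

Key step: step 9

Assumption: the naphthazarin core equilibrates rapidly between its 1,4-quinone and 5,8-quinone tautomers, so the last step gives one compound, drawn as the tautomer of the target (C1–C8a are the naphthalene atoms of the target, C1' is the carbinol carbon of the side chain).

**Step 1**
Reactants: 1 2-bromo-1,4-dimethoxybenzene; 2 1,1-diethoxyethene
Product: 5 2,5-dimethoxybicyclo[4.2.0]octa-1,3,5-trien-7-one (3,6-dimethoxybenzocyclobutenone), via 3,6-dimethoxybenzyne 3 (not isolated), via diethyl ketal 4 (not isolated)
Conditions: NaNH2, THF, reflux; then 1 M aq HCl, THF, rt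
Reagents that add atoms: water, O
Why: Amide-induced dehydrobromination gives the symmetrical aryne 3, which the electron-rich ketene acetal traps in a [2+2] aryne cycloaddition without any regiochemical choice, and dilute acid hydrolyses ketal 4 to the ketone.

**Step 2**
Reactants: 5 2,5-dimethoxybicyclo[4.2.0]octa-1,3,5-trien-7-one
Product: 6 8,8-dibromo-2,5-dimethoxybicyclo[4.2.0]octa-1,3,5-trien-7-one
Conditions: NBS (2.2 equiv), (PhCO2)2 (cat.), PhCF3, reflux, hν
Reagents that add atoms: N-bromosuccinimide, O=C1CCC(=O)N1Br
Why: Wohl–Ziegler radical bromination should take place twice at the only benzylic CH2, which is also α to the carbonyl, while the non-polar radical conditions spare the aryl C–H bonds.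

**Step 3**
Reactants: 6 8,8-dibromo-2,5-dimethoxybicyclo[4.2.0]octa-1,3,5-trien-7-one
Product: 7 2,5-dimethoxybicyclo[4.2.0]octa-1,3,5-triene-7,8-dione (3,6-dimethoxybenzocyclobutenedione)
Conditions: AgO2CCF3 (2.2 equiv), MeCN/H2O, rt to 50 °C
Reagents that add atoms: water, O
Why: Silver-assisted hydrolysis of the benzylic gem-dibromide (halide abstraction, capture by water, loss of HBr) should unveil the second carbonyl under nearly neutral conditions.

**Step 4**
Reactants: 8 4-methylpent-3-enoic acid
Product: 10 N-methoxy-N,4-dimethylpent-3-enamide, via acyl imidazole 9 (not isolated)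
Conditions: CDI, CH2Cl2, rt; then MeNH(OMe)·HCl, rt
Reagents that add atoms: N,O-dimethylhydroxylamine hydrochloride, CNOC.Cl
Why: Weinreb amide synthesis through the acyl imidazole needs no base strong enough to move the β,γ-double bond into conjugation.

**Step 5**
Reactants: 10 N-methoxy-N,4-dimethylpent-3-enamide; 11 ethynyltrimethylsilane
Product: 13 6-methyl-1-(trimethylsilyl)hept-5-en-1-yn-3-one, via lithium acetylide 12 (not isolated)
Conditions: 11, n-BuLi, THF, −78 °C; then 10, −78 to 0 °C; then cold 1 M aq HCl
Reagents that add atoms: none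
Why: Weinreb ketone synthesis: the acetylide adds once because the chelated tetrahedral lithium intermediate survives until the cold acidic quench, which also protonates the liberated amine before it can add to the ynone.

**Step 6**
Reactants: 13 6-methyl-1-(trimethylsilyl)hept-5-en-1-yn-3-one
Product: 15 (3R)-6-methylhept-5-en-1-yn-3-ol, via silyl alkynol 14 (not isolated)
Conditions: RuCl[(R,R)-TsDPEN](p-cymene) (1 mol %), i-PrOH, rt; then K2CO3 (cat.), MeOH, rt
Reagents that add atoms: none
Why: Noyori asymmetric transfer hydrogenation of an alkynyl ketone with the (R,R)-configured catalyst should deliver hydride to the carbonyl face that gives the (R)-propargylic alcohol (the alkyne acts as the π-substituent that the catalyst recognises), this reduction being practically irreversible, and methanolysis then cleaves the C–Si bond.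

**Step 7**
Reactants: 15 (3R)-6-methylhept-5-en-1-yn-3-ol; 7 2,5-dimethoxybicyclo[4.2.0]octa-1,3,5-triene-7,8-dione
Product: 17 8-hydroxy-8-[(3R)-3-hydroxy-6-methylhept-5-en-1-yn-1-yl]-2,5-dimethoxybicyclo[4.2.0]octa-1,3,5-trien-7-one (both C8 epimers), via dilithio alkynol 16 (not isolated)
Conditions: 15, n-BuLi (2.0 equiv), THF, −78 to 0 °C; then 7, THF, −78 °C; then AcOH, −78 °C
Reagents that add atoms: none
Why: 1,2-Addition of the lithium acetylide to one of the two equivalent strained carbonyl groups, after which the lithium alkoxide shields the neighbouring carbonyl from a second addition; the new tertiary carbinol centre forms without control, which is of no consequence because it becomes sp2 in step 9.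

**Step 8**
Reactants: 17 8-hydroxy-8-[(3R)-3-hydroxy-6-methylhept-5-en-1-yn-1-yl]-2,5-dimethoxybicyclo[4.2.0]octa-1,3,5-trien-7-one
Product: 18 8-hydroxy-8-[(1Z,3R)-3-hydroxy-6-methylhepta-1,5-dien-1-yl]-2,5-dimethoxybicyclo[4.2.0]octa-1,3,5-trien-7-one (both C8 epimers)
Conditions: H2 (1 atm), Pd/CaCO3 poisoned with Pb(OAc)2 (Lindlar catalyst), quinoline, EtOAc, rt
Reagents that add atoms: none
Why: Lindlar semihydrogenation adds H2 syn to the alkyne and should stop at the (Z)-alkene, leaving the trisubstituted alkene and the ketone untouched.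

**Step 9**
Reactants: 18 8-hydroxy-8-[(1Z,3R)-3-hydroxy-6-methylhepta-1,5-dien-1-yl]-2,5-dimethoxybicyclo[4.2.0]octa-1,3,5-trien-7-one
Product: 22 2-[(1R)-1-hydroxy-4-methylpent-3-en-1-yl]-5,8-dimethoxynaphthalene-1,4-dione, via o-quinoid dienylketene 19 (not isolated), via dienone tautomer 20 (not isolated), via hydroquinone 21 (not isolated)
Conditions: p-xylene (0.01 M, degassed), 138 °C; then Ag2O, MgSO4, rt
Reagents that add atoms: none
Why: Heating should cleave the C7–C8 bond of the cyclobutenone in a conrotatory 4π electrocyclic opening to o-quinoid dienylketene 19, whose ketene carbon (future C1) and alkene terminus (future C2) then join in a disrotatory 6π electrocyclization; enolization of dienone 20 gives hydroquinone 21, which monovalent silver oxide dehydrogenates to the quinone. The closest known reaction type is the thermal ring expansion of 4-alkenyl-4-hydroxycyclobutenones to hydroquinones, here in its benzo-fused form. Ring B closes in the 6π-electrocyclic mode with rearomatization of ring A as driving force, and because the path is closed-shell the 4-methylpent-3-enyl alkene is not engaged, as it could be by the aryl radical of the corresponding alkynyl rearrangement. No stereocentre of 22 is formed here: both C8 epimers of 18 and the transient C2 centre of 20 converge on one product, and C1' keeps its (R) configuration because none of its bonds is broken. The step needs the hydroxyl to rotate outward so that the alkenyl group ends up beside the ketene, and it needs ring closure to outrun capture of the ketene by the C1' hydroxyl; the first is secured by the donor OH on the breaking bond (helped by a hydrogen bond to the peri methoxy group), the second by the linear, unsubstituted ketene terminus that tolerates the inward (Z) substituent, together with high dilution.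

**Step 10**
Reactants: 22 2-[(1R)-1-hydroxy-4-methylpent-3-en-1-yl]-5,8-dimethoxynaphthalene-1,4-dione; 23 3-methylbut-2-enoic acid
Product: 24 (1R)-1-(5,8-dimethoxy-1,4-dioxo-1,4-dihydronaphthalen-2-yl)-4-methylpent-3-en-1-yl 3-methylbut-2-enoate
Conditions: DCC, DMAP (cat.), CH2Cl2, 0 °C to rt
Reagents that add atoms: none
Why: Steglich esterification of the only free hydroxyl leaves the C1'–O bond intact, so the (R) configuration is retained, and carbodiimide activation avoids the vinylketene route to the deconjugated ester.

**Step 11**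
Reactants: 24 (1R)-1-(5,8-dimethoxy-1,4-dioxo-1,4-dihydronaphthalen-2-yl)-4-methylpent-3-en-1-yl 3-methylbut-2-enoate
Product: 26 (1R)-1-(5,8-dihydroxy-1,4-dioxo-1,4-dihydronaphthalen-2-yl)-4-methylpent-3-en-1-yl 3-methylbut-2-enoate (the target), via diquinone 25 (not isolated)
Conditions: AgO, 6 M HNO3, 1,4-dioxane, rt, 10 min; then aq Na2S2O4
Reagents that add atoms: water, O
Why: Oxidative demethylation of the hydroquinone dimethyl ether ring by divalent silver oxide should give diquinone 25, and two-electron reduction by dithionite returns the naphthazarin, whose tautomers are one compound so that the site of reduction is immaterial, while the brief oxidation should spare the alkene and both ester groups.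

**Compound list**
1 | 2-bromo-1,4-dimethoxybenzene | COc1ccc(OC)c(Br)c1 | starting material
2 | 1,1-diethoxyethene | C=C(OCC)OCC | starting material
3 | 3,6-dimethoxybenzyne | COC1=CC=C(OC)C#C1 | intermediate, not isolated
4 | 7,7-diethoxy-2,5-dimethoxybicyclo[4.2.0]octa-1,3,5-triene | CCOC1(OCC)Cc2c(OC)ccc(OC)c21 | intermediate, not isolated
5 | 2,5-dimethoxybicyclo[4.2.0]octa-1,3,5-trien-7-one | COc1ccc(OC)c2c1CC2=O | intermediate
6 | 8,8-dibromo-2,5-dimethoxybicyclo[4.2.0]octa-1,3,5-trien-7-one | COc1ccc(OC)c2c1C(Br)(Br)C2=O | intermediate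
7 | 2,5-dimethoxybicyclo[4.2.0]octa-1,3,5-triene-7,8-dione | COc1ccc(OC)c2c1C(=O)C2=O | intermediate
8 | 4-methylpent-3-enoic acid | CC(C)=CCC(=O)O | starting material
9 | 1-(imidazol-1-yl)-4-methylpent-3-en-1-one | CC(C)=CCC(=O)n1ccnc1 | intermediate, not isolated
10 | N-methoxy-N,4-dimethylpent-3-enamide | CC(C)=CCC(=O)N(C)OC | intermediate
11 | ethynyltrimethylsilane | C#C[Si](C)(C)C | starting material
12 | lithium (trimethylsilyl)acetylide | [Li]C#C[Si](C)(C)C | intermediate, not isolated
13 | 6-methyl-1-(trimethylsilyl)hept-5-en-1-yn-3-one | CC(C)=CCC(=O)C#C[Si](C)(C)C | intermediate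
14 | (3R)-6-methyl-1-(trimethylsilyl)hept-5-en-1-yn-3-ol | C[Si](C)(C)C#C[C@H](O)CC=C(C)C | intermediate, not isolated
15 | (3R)-6-methylhept-5-en-1-yn-3-ol | C#C[C@H](O)CC=C(C)C | intermediate
16 | dilithio derivative of 15 (lithium acetylide, lithium alkoxide) | [Li]C#C[C@H](O[Li])CC=C(C)C | intermediate, not isolated
17 | 8-hydroxy-8-[(3R)-3-hydroxy-6-methylhept-5-en-1-yn-1-yl]-2,5-dimethoxybicyclo[4.2.0]octa-1,3,5-trien-7-one, both C8 epimers | COc1ccc(OC)c2c1C(=O)C2(O)C#C[C@H](O)CC=C(C)C | intermediate
18 | 8-hydroxy-8-[(1Z,3R)-3-hydroxy-6-methylhepta-1,5-dien-1-yl]-2,5-dimethoxybicyclo[4.2.0]octa-1,3,5-trien-7-one, both C8 epimers | COc1ccc(OC)c2c1C(=O)C2(O)/C=C\[C@H](O)CC=C(C)C | intermediate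
19 | o-quinoid dienylketene (ring-opened 18, alkenyl group next to the ketene) | COC1=CC=C(OC)C(=C=O)/C1=C(/O)\C=C/[C@H](O)CC=C(C)C | intermediate, not isolated
20 | 4-hydroxy-2-[(1R)-1-hydroxy-4-methylpent-3-en-1-yl]-5,8-dimethoxy-2H-naphthalen-1-one, both C2 epimers | COc1ccc(OC)c2c1C(O)=CC([C@H](O)CC=C(C)C)C2=O | intermediate, not isolated
21 | 2-[(1R)-1-hydroxy-4-methylpent-3-en-1-yl]-5,8-dimethoxynaphthalene-1,4-diol | COc1ccc(OC)c2c(O)c([C@H](O)CC=C(C)C)cc(O)c12 | intermediate, not isolated
22 | 2-[(1R)-1-hydroxy-4-methylpent-3-en-1-yl]-5,8-dimethoxynaphthalene-1,4-dione | COc1ccc(OC)c2c1C(=O)C=C([C@H](O)CC=C(C)C)C2=O | intermediate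
23 | 3-methylbut-2-enoic acid | CC(C)=CC(=O)O | starting material
24 | (1R)-1-(5,8-dimethoxy-1,4-dioxo-1,4-dihydronaphthalen-2-yl)-4-methylpent-3-en-1-yl 3-methylbut-2-enoate | COc1ccc(OC)c2c1C(=O)C=C([C@H](OC(=O)C=C(C)C)CC=C(C)C)C2=O | intermediate
25 | (1R)-4-methyl-1-(1,4,5,8-tetraoxo-1,4,5,8-tetrahydronaphthalen-2-yl)pent-3-en-1-yl 3-methylbut-2-enoate | O=C1C=CC(=O)C2=C1C(=O)C=C([C@H](OC(=O)C=C(C)C)CC=C(C)C)C2=O | intermediate, not isolated
26 | (1R)-1-(5,8-dihydroxy-1,4-dioxo-1,4-dihydronaphthalen-2-yl)-4-methylpent-3-en-1-yl 3-methylbut-2-enoate | CC(C)=CC[C@@H](OC(=O)C=C(C)C)C1=CC(=O)c2c(O)ccc(O)c2C1=O | target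

**Step count.** Total: 11 steps. Longest linear sequence: 8 steps (steps 4, 5, 6, 7, 8, 9, 10, 11 from acid 8; the arene branch, steps 1, 2, 3, 7, 8, 9, 10, 11, is equally long).

**Steps most likely to fail**

1. Step 9. The electron-rich hydroquinone 21 may lose water at C1' through an o-quinone methide during prolonged heating (loss or racemisation of the stereocentre), or the ring opening of the benzo-fused cyclobutenone may be too slow at this temperature. The fallback sets out from dione 7 and alkynol 15 and comes back at quinone 22. Dione 7 is treated with CoCl(PPh3)3 (monovalent cobalt) in chlorobenzene, which should insert into the bond between the two carbonyl carbons to give the trivalent cobalt metallacycle chloro(3,6-dimethoxyphthaloyl)bis(triphenylphosphine)cobalt F1. Chloride abstraction with AgBF4 in MeCN, then addition of 15 at 80 °C, should give 22 by alkyne insertion and reductive elimination. This path is closed-shell, runs at lower temperature and never passes through the hydroquinone.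

2. Step 11. The oxidation may attack the electron-rich trisubstituted alkene, stall on the electron-poor dimethoxy ring, or the acid may cleave the activated C1' ester. The fallback sets out from 24 and comes back at 26 without a new compound: MgI2·OEt2 in toluene at rt to 60 °C. This is a non-oxidative cleavage of the two O–CH3 bonds, directed by chelation of magnesium between each peri methoxy oxygen and its neighbouring quinone carbonyl, followed by aqueous work-up.

3. Step 8. Hydrogen uptake at the hindered alkyne may be sluggish or run on to the alkane, and the amine additive may trigger base-induced cleavage of the strained α-ketol. The fallback sets out from 15 (and 7) and comes back at 22; it replaces the semihydrogenation by a preformed (E)-alkenyl nucleophile. Alkynol 15 is silylated (TBSCl, imidazole, DMF) to tert-butyldimethyl{[(3R)-6-methylhept-5-en-1-yn-3-yl]oxy}silane F2. Hydrozirconation with Cp2Zr(H)Cl in THF and iodinolysis with I2 give the (E)-vinyl iodide tert-butyl{[(1E,3R)-1-iodo-6-methylhepta-1,5-dien-3-yl]oxy}dimethylsilane F3. Iodine–lithium exchange (t-BuLi, Et2O, −78 °C) and addition to 7 give the (E)-alkenyl carbinol 8-[(1E,3R)-3-(tert-butyldimethylsilyloxy)-6-methylhepta-1,5-dien-1-yl]-8-hydroxy-2,5-dimethoxybicyclo[4.2.0]octa-1,3,5-trien-7-one F4. Thermolysis and Ag2O oxidation as in step 9 give the silyl ether 2-[(1R)-1-(tert-butyldimethylsilyloxy)-4-methylpent-3-en-1-yl]-5,8-dimethoxynaphthalene-1,4-dione F5, and HF·pyridine in THF returns 22.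

**Further compounds**
F1 | step 9 | chloro(3,6-dimethoxyphthaloyl)bis(triphenylphosphine)cobalt | COc1ccc(OC)c2c1C(=O)[Co-2](Cl)([P+](c3ccccc3)(c3ccccc3)c3ccccc3)([P+](c3ccccc3)(c3ccccc3)c3ccccc3)C2=O
F2 | step 8 | tert-butyldimethyl{[(3R)-6-methylhept-5-en-1-yn-3-yl]oxy}silane | C#C[C@H](O[Si](C)(C)C(C)(C)C)CC=C(C)C
F3 | step 8 | tert-butyl{[(1E,3R)-1-iodo-6-methylhepta-1,5-dien-3-yl]oxy}dimethylsilane | I/C=C/[C@H](O[Si](C)(C)C(C)(C)C)CC=C(C)C
F4 | step 8 | 8-[(1E,3R)-3-(tert-butyldimethylsilyloxy)-6-methylhepta-1,5-dien-1-yl]-8-hydroxy-2,5-dimethoxybicyclo[4.2.0]octa-1,3,5-trien-7-one | COc1ccc(OC)c2c1C(=O)C2(O)/C=C/[C@H](O[Si](C)(C)C(C)(C)C)CC=C(C)C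
F5 | step 8 | 2-[(1R)-1-(tert-butyldimethylsilyloxy)-4-methylpent-3-en-1-yl]-5,8-dimethoxynaphthalene-1,4-dione | COc1ccc(OC)c2c1C(=O)C=C([C@H](O[Si](C)(C)C(C)(C)C)CC=C(C)C)C2=O
F0 | step 11 | none | none
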